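**Plan**

- Numbering used here: ring C1 (C–Me, epoxide), C2 (epoxide CH), C3 (CH2), C4 (CH bearing the side chain), C5 (CH–O-angelate), C6 (C=O); side chain C7 (the =CH2-bearing carbon) and C8 (carbinol).
- Retrosynthetic cuts: C5–O angelate (with inversion) and C8–O senecioate; the epoxide back to a 2-methylcyclohex-2-enone; C7–C8; a 1,3-carbonyl transposition (C6 to C2); then the carbocycle at C4–C5 and C1–C6.
- Enabling feature: the six-membered carbocycle is oxygenated at C6 and C2 on both sides of the methyl-bearing C1 (an aldol/enone pattern) and at C5 next to C6. C5–C6 is therefore an α-silyloxyacetaldehyde (donor at C5, acceptor at C6), and C1–C4 is an ethyl enone (acceptor at C4, donor at C1 through a carbonyl at C2).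
- Forward: one amine-catalysed Michael/aldol condensation joins aldehyde and enynone to the cyclohexenone. The carbonyl is then moved from C2 to C6, the side chain is coupled at C7–C8, the enone is epoxidised, and the two esters are installed.
- Stereochemistry: C4 and C5 come from the prolinol catalyst in the key step; C5 is formed trans to C4 and inverted in the last step. C8 comes from a chiral chromium ligand. C1 and C2 come from the C4 substituent by substrate control.

Key step: step 2

Remark (assumption): the syn sense of the enamine Michael addition known for nitroalkenes and vinyl ketones is taken to hold for enynone 3; the syn adduct corresponds to the 4,5-trans ring.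

**Step 1**
Reactants: 1 3-(trimethylsilyl)prop-2-ynal; 2 diethyl (2-oxobutyl)phosphonate
Product: 3 (4E)-7-(trimethylsilyl)hept-4-en-6-yn-3-one
Conditions: LiCl, i-Pr2NEt, MeCN, 0 °C → rt
Reagents that add atoms: none
Why: Horner–Wadsworth–Emmons olefination of a β-keto phosphonate under mild LiCl/amine conditions, which the alkynylsilane tolerates, should give the E-enone.

**Step 2**
Reactants: 3 (4E)-7-(trimethylsilyl)hept-4-en-6-yn-3-one; 4 [(tert-butyldimethylsilyl)oxy]acetaldehyde
Product: 7 (4S,5R)-4-[(tert-butyldimethylsilyl)oxy]-2-methyl-5-[(trimethylsilyl)ethynyl]cyclohex-2-en-1-one, via Michael adduct 5 (not isolated), via aldol adduct 6 (not isolated)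
Conditions: (S)-α,α-diphenylprolinol trimethylsilyl ether (20 mol %), PhCO2H (20 mol %), toluene, 0 °C → rt; then p-TsOH·H2O (20 mol %), 40 °C, one pot
Reagents that add atoms: none
Why: The catalyst condenses with 4 to an E-enamine whose C5 adds to C4 of 3 (Michael addition, gives 5); after hydrolysis the ethyl ketone enolises towards C1 and attacks the freed aldehyde carbon C6 (6-enolendo-exo-trig aldol, gives 6), and acid-promoted loss of water gives enone 7. The closest known reaction type is the diarylprolinol silyl ether-catalysed Michael addition of aldehydes, α-oxygenated ones included, to enones and nitroalkenes, followed by intramolecular aldol condensation to a cyclohexenone. C5 is set by the catalyst, whose diphenyl(silyloxy)methyl group shields one enamine face, and C4 by the acyclic synclinal transition state that gives the syn adduct, which becomes the 4,5-trans ring; the two carbinol centres of 6 are lost on dehydration. The step needs 1,4-addition ahead of 1,6-addition and of self-aldol of 4, and ring closure through C1: the alkyne terminus is silyl-capped, the β-carbon carries only a slim alkynyl group, and enolisation towards C3 could only close a four-membered ring.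

**Step 3**
Reactants: 7 (4S,5R)-4-[(tert-butyldimethylsilyl)oxy]-2-methyl-5-[(trimethylsilyl)ethynyl]cyclohex-2-en-1-one
Product: 8 (1S,4R,5R,6S)-5-[(tert-butyldimethylsilyl)oxy]-4-ethynyl-1-methyl-7-oxabicyclo[4.1.0]heptan-2-one
Conditions: 30% aq. H2O2, NaOH (0.3 equiv), MeOH, 0 °C → rt
Reagents that add atoms: hydrogen peroxide, OO
Why: Weitz–Scheffer nucleophilic epoxidation of the enone (hydroperoxide should add to C6 anti to the neighbouring silyloxy group; this epoxide configuration is erased later) while methoxide cleaves the C(sp)–Si bond to free the terminal alkyne.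

**Step 4**
Reactants: 8 (1S,4R,5R,6S)-5-[(tert-butyldimethylsilyl)oxy]-4-ethynyl-1-methyl-7-oxabicyclo[4.1.0]heptan-2-one
Product: 9 (1R,5R,6R)-6-[(tert-butyldimethylsilyl)oxy]-5-ethynyl-2-methylcyclohex-2-en-1-ol
Conditions: N2H4·H2O, AcOH (cat.), MeOH, 0 °C → rt
Reagents that add atoms: none
Why: Wharton transposition, in which the epoxy hydrazone opens to an alkenyldiazene that loses N2, should move the oxygen from C2 to C6 and the double bond to C1=C2 (the carvone oxide to carveol change) without touching C4 or C5.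

**Step 5**
Reactants: 9 (1R,5R,6R)-6-[(tert-butyldimethylsilyl)oxy]-5-ethynyl-2-methylcyclohex-2-en-1-ol
Product: 11 (1R,5S,6R)-6-[(tert-butyldimethylsilyl)oxy]-5-(1-iodoethenyl)-2-methylcyclohex-2-en-1-ol, via alkenylalane 10 (not isolated)
Conditions: i-Bu2AlH (2.3 equiv), NiCl2(dppp) (3 mol %), THF, 0 °C → rt; then N-iodosuccinimide, −20 → 0 °C; aq. potassium sodium tartrate
Reagents that add atoms: N-iodosuccinimide, O=C1CCC(=O)N1I
Why: Nickel-catalysed α-selective (Markovnikov) hydroalumination of the terminal alkyne, followed by iodinolysis of the C–Al bond, should give the 1,1-disubstituted alkenyl iodide; the hydroxyl is carried as its aluminium alkoxide and no carbonyl group is present at this stage.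

**Step 6**
Reactants: 11 (1R,5S,6R)-6-[(tert-butyldimethylsilyl)oxy]-5-(1-iodoethenyl)-2-methylcyclohex-2-en-1-ol
Product: 12 (5S,6R)-6-[(tert-butyldimethylsilyl)oxy]-5-(1-iodoethenyl)-2-methylcyclohex-2-en-1-one
Conditions: MnO2, CH2Cl2, rt
Reagents that add atoms: none
Why: Chemoselective oxidation of the secondary allylic alcohol by activated MnO2 should complete the 1,3-carbonyl transposition and leave the alkenyl iodide and the silyl ether untouched.

**Step 7**
Reactants: 13 4-methylpent-3-en-1-ol
Product: 14 4-methylpent-3-enal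
Conditions: Dess–Martin periodinane, CH2Cl2, 0 °C; used at once as a solution
Reagents that add atoms: none
Why: Dess–Martin oxidation of the homoallylic primary alcohol under non-basic conditions should give the β,γ-unsaturated aldehyde without migration of the double bond into conjugation.

**Step 8**
Reactants: 12 (5S,6R)-6-[(tert-butyldimethylsilyl)oxy]-5-(1-iodoethenyl)-2-methylcyclohex-2-en-1-one; 14 4-methylpent-3-enal
Product: 15 (5R,6R)-6-[(tert-butyldimethylsilyl)oxy]-5-[(3S)-3-hydroxy-6-methylhepta-1,5-dien-2-yl]-2-methylcyclohex-2-en-1-one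
Conditions: CrCl2 (3 equiv), NiCl2 (2 mol %), chiral 2-(4-isopropyl-4,5-dihydrooxazol-2-yl)aryl methanesulfonamide ligand (3.3 equiv), Et3N, THF, rt
Reagents that add atoms: none
Why: Nozaki–Hiyama–Kishi coupling, in which zerovalent nickel inserts into the C–I bond and the alkenyl group passes to chromium to give an alkenylchromium species of trivalent chromium that adds only to the aldehyde, should form C7–C8 in the presence of the enone, and the sulfonamide ligand on chromium selects the aldehyde face so that C8 is set as S by reagent control (ligand enantiomer chosen accordingly).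

**Step 9**
Reactants: 15 (5R,6R)-6-[(tert-butyldimethylsilyl)oxy]-5-[(3S)-3-hydroxy-6-methylhepta-1,5-dien-2-yl]-2-methylcyclohex-2-en-1-one; 16 3-methylbut-2-enoic acid
Product: 17 (3S)-2-[(1R,2R)-2-[(tert-butyldimethylsilyl)oxy]-4-methyl-3-oxocyclohex-4-en-1-yl]-6-methylhepta-1,5-dien-3-yl 3-methylbut-2-enoate
Conditions: N,N′-dicyclohexylcarbodiimide, DMAP (cat.), CH2Cl2, 0 °C → rt
Reagents that add atoms: none
Why: Steglich esterification of the secondary allylic alcohol should install the senecioate while avoiding the ketene pathway (and so the deconjugation) that is open to the acid chloride with amine bases.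

**Step 10**
Reactants: 17 (3S)-2-[(1R,2R)-2-[(tert-butyldimethylsilyl)oxy]-4-methyl-3-oxocyclohex-4-en-1-yl]-6-methylhepta-1,5-dien-3-yl 3-methylbut-2-enoate
Product: 18 (3S)-2-[(1S,3R,4R,6S)-3-[(tert-butyldimethylsilyl)oxy]-1-methyl-2-oxo-7-oxabicyclo[4.1.0]heptan-4-yl]-6-methylhepta-1,5-dien-3-yl 3-methylbut-2-enoate
Conditions: t-BuOOH (5.5 M in decane), DBU (0.5 equiv), CH2Cl2, 0 °C → rt
Reagents that add atoms: tert-butyl hydroperoxide, CC(C)(C)OO
Why: Nucleophilic epoxidation of the 2-methylcyclohex-2-enone, in which the peroxide anion adds axially to C2 on the face opposite the equatorial C4 substituent as in the epoxidation of carvone, should set C1 and C2 by substrate control, and the β,β-disubstituted senecioate and the isolated alkenes should not react.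

**Step 11**
Reactants: 18 (3S)-2-[(1S,3R,4R,6S)-3-[(tert-butyldimethylsilyl)oxy]-1-methyl-2-oxo-7-oxabicyclo[4.1.0]heptan-4-yl]-6-methylhepta-1,5-dien-3-yl 3-methylbut-2-enoate
Product: 19 (3S)-2-[(1S,3R,4R,6S)-3-hydroxy-1-methyl-2-oxo-7-oxabicyclo[4.1.0]heptan-4-yl]-6-methylhepta-1,5-dien-3-yl 3-methylbut-2-enoate
Conditions: HF·pyridine, pyridine, THF, 0 °C → rt
Reagents that add atoms: none
Why: Buffered fluoride cleavage of the secondary silyl ether should free the C5 hydroxyl without opening the epoxide or epimerising the α-hydroxy ketone.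

**Step 12**
Reactants: 19 (3S)-2-[(1S,3R,4R,6S)-3-hydroxy-1-methyl-2-oxo-7-oxabicyclo[4.1.0]heptan-4-yl]-6-methylhepta-1,5-dien-3-yl 3-methylbut-2-enoate; 20 (2Z)-2-methylbut-2-enoic acid (angelic acid)
Product: 21 (1S,3S,4R,6S)-1-methyl-4-[(3S)-6-methyl-3-[(3-methylbut-2-enoyl)oxy]hepta-1,5-dien-2-yl]-2-oxo-7-oxabicyclo[4.1.0]heptan-3-yl (2Z)-2-methylbut-2-enoate (CNP0414062.1)
Conditions: PPh3, diisopropyl azodicarboxylate, toluene, 0 °C → rt
Reagents that add atoms: none
Why: Mitsunobu esterification, in which the C5 hydroxyl is activated as an alkoxyphosphonium ion and displaced by angelate in an SN2 step helped by the adjacent carbonyl, should invert C5 to the required cis relation with the C4 side chain and bring in the Z-enoate as a carboxylate nucleophile, so that it is never activated as an acyl donor and cannot isomerise to the tiglate.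

**Compound list**

1 | 3-(trimethylsilyl)prop-2-ynal | C[Si](C)(C)C#CC=O | starting material
2 | diethyl (2-oxobutyl)phosphonate | CCC(=O)CP(=O)(OCC)OCC | starting material
3 | (4E)-7-(trimethylsilyl)hept-4-en-6-yn-3-one | CCC(=O)/C=C/C#C[Si](C)(C)C | intermediate
4 | [(tert-butyldimethylsilyl)oxy]acetaldehyde | CC(C)(C)[Si](C)(C)OCC=O | starting material
5 | (2R,3R)-2-[(tert-butyldimethylsilyl)oxy]-5-oxo-3-[(trimethylsilyl)ethynyl]heptanal (Michael adduct) | O=C[C@H](O[Si](C)(C)C(C)(C)C)[C@@H](C#C[Si](C)(C)C)CC(=O)CC | intermediate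
6 | (4R,5R)-4-[(tert-butyldimethylsilyl)oxy]-3-hydroxy-2-methyl-5-[(trimethylsilyl)ethynyl]cyclohexan-1-one (aldol adduct; C2 and C3 not controlled and lost on dehydration) | O=C1C[C@H](C#C[Si](C)(C)C)[C@@H](O[Si](C)(C)C(C)(C)C)C(O)C1C | intermediate
7 | (4S,5R)-4-[(tert-butyldimethylsilyl)oxy]-2-methyl-5-[(trimethylsilyl)ethynyl]cyclohex-2-en-1-one | O=C1C[C@H](C#C[Si](C)(C)C)[C@@H](O[Si](C)(C)C(C)(C)C)C=C1C | intermediate
8 | (1S,4R,5R,6S)-5-[(tert-butyldimethylsilyl)oxy]-4-ethynyl-1-methyl-7-oxabicyclo[4.1.0]heptan-2-one | O=C1C[C@H](C#C)[C@@H](O[Si](C)(C)C(C)(C)C)[C@@H]2O[C@]12C | intermediate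
9 | (1R,5R,6R)-6-[(tert-butyldimethylsilyl)oxy]-5-ethynyl-2-methylcyclohex-2-en-1-ol | O[C@@H]1C(C)=CC[C@H](C#C)[C@H]1O[Si](C)(C)C(C)(C)C | intermediate
10 | diisobutylaluminium alkoxide of 9 carrying a 1-(diisobutylalumanyl)ethenyl group in place of the ethynyl group (alkenylalane; configuration as in 11) | CC(C)C[Al](CC(C)C)O[C@@H]1C(C)=CC[C@H](C(=C)[Al](CC(C)C)CC(C)C)[C@H]1O[Si](C)(C)C(C)(C)C | intermediate
11 | (1R,5S,6R)-6-[(tert-butyldimethylsilyl)oxy]-5-(1-iodoethenyl)-2-methylcyclohex-2-en-1-ol | O[C@@H]1C(C)=CC[C@H](C(I)=C)[C@H]1O[Si](C)(C)C(C)(C)C | intermediate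
12 | (5S,6R)-6-[(tert-butyldimethylsilyl)oxy]-5-(1-iodoethenyl)-2-methylcyclohex-2-en-1-one | O=C1C(C)=CC[C@H](C(I)=C)[C@H]1O[Si](C)(C)C(C)(C)C | intermediate
13 | 4-methylpent-3-en-1-ol | CC(C)=CCCO | starting material
14 | 4-methylpent-3-enal | CC(C)=CCC=O | intermediate
15 | (5R,6R)-6-[(tert-butyldimethylsilyl)oxy]-5-[(3S)-3-hydroxy-6-methylhepta-1,5-dien-2-yl]-2-methylcyclohex-2-en-1-one | O=C1C(C)=CC[C@H](C(=C)[C@@H](O)CC=C(C)C)[C@H]1O[Si](C)(C)C(C)(C)C | intermediate
16 | 3-methylbut-2-enoic acid | CC(C)=CC(=O)O | starting material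
17 | (3S)-2-[(1R,2R)-2-[(tert-butyldimethylsilyl)oxy]-4-methyl-3-oxocyclohex-4-en-1-yl]-6-methylhepta-1,5-dien-3-yl 3-methylbut-2-enoate | O=C1C(C)=CC[C@H](C(=C)[C@@H](OC(=O)C=C(C)C)CC=C(C)C)[C@H]1O[Si](C)(C)C(C)(C)C | intermediate
18 | (3S)-2-[(1S,3R,4R,6S)-3-[(tert-butyldimethylsilyl)oxy]-1-methyl-2-oxo-7-oxabicyclo[4.1.0]heptan-4-yl]-6-methylhepta-1,5-dien-3-yl 3-methylbut-2-enoate | C=C([C@H](CC=C(C)C)OC(=O)C=C(C)C)[C@H]1C[C@@H]2O[C@]2(C)C(=O)[C@@H]1O[Si](C)(C)C(C)(C)C | intermediate
19 | (3S)-2-[(1S,3R,4R,6S)-3-hydroxy-1-methyl-2-oxo-7-oxabicyclo[4.1.0]heptan-4-yl]-6-methylhepta-1,5-dien-3-yl 3-methylbut-2-enoate | C=C([C@H](CC=C(C)C)OC(=O)C=C(C)C)[C@H]1C[C@@H]2O[C@]2(C)C(=O)[C@@H]1O | intermediate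
20 | (2Z)-2-methylbut-2-enoic acid (angelic acid) | C/C=C(/C)C(=O)O | starting material
21 | (1S,3S,4R,6S)-1-methyl-4-[(3S)-6-methyl-3-[(3-methylbut-2-enoyl)oxy]hepta-1,5-dien-2-yl]-2-oxo-7-oxabicyclo[4.1.0]heptan-3-yl (2Z)-2-methylbut-2-enoate | C=C([C@H](CC=C(C)C)OC(=O)C=C(C)C)[C@H]1C[C@@H]2O[C@]2(C)C(=O)[C@H]1OC(=O)/C(C)=C\C | target

**Totals**

Total step count: 12. Longest linear sequence: 11 steps (steps 1–6 and 8–12; step 7 prepares the aldehyde partner).

**Steps most likely to fail**

1. Step 2. Conjugate addition to the β-substituted enynone may be too slow, so that self-condensation of 4 takes over, or the syn relation may be eroded by enamine-mediated epimerisation at C5 before ring closure. The fallback sets out from 4 and returns at 9. The same amine-catalysed Michael/aldol condensation is run on a doubly activated acceptor, a class for which this addition is established: 4 and ethyl (2E)-4-oxohex-2-enoate F1 are joined under the conditions of step 2 (addition at the carbon β to the ketone) to give ethyl (1S,2S)-2-[(tert-butyldimethylsilyl)oxy]-4-methyl-5-oxocyclohex-3-ene-1-carboxylate F2. Epoxidation (t-BuOOH, DBU, CH2Cl2) should give ethyl (1S,2R,3S,6S)-2-[(tert-butyldimethylsilyl)oxy]-6-methyl-5-oxo-7-oxabicyclo[4.1.0]heptane-3-carboxylate F3, and Wharton transposition (N2H4·H2O, AcOH, MeOH) ethyl (1S,5R,6R)-6-[(tert-butyldimethylsilyl)oxy]-5-hydroxy-4-methylcyclohex-3-ene-1-carboxylate F4. Reduction of the ester with i-Bu2AlH (CH2Cl2, −78 °C) should give (1S,5R,6R)-6-[(tert-butyldimethylsilyl)oxy]-5-hydroxy-4-methylcyclohex-3-ene-1-carbaldehyde F5, and Ohira–Bestmann homologation (dimethyl (1-diazo-2-oxopropyl)phosphonate, K2CO3, MeOH) turns the formyl group into the ethynyl group of 9.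

2. Step 12. Displacement at the hindered C5, next to the bulky C4 substituent, may be slow, so that elimination or enolisation of the α-hydroxy ketone competes with inversion. The fallback sets out from 19 and returns at 21. The hydroxyl is first made a discrete leaving group: Tf2O, pyridine, CH2Cl2, −40 °C should give (3S)-2-[(1S,3R,4R,6S)-1-methyl-2-oxo-3-{[(trifluoromethyl)sulfonyl]oxy}-7-oxabicyclo[4.1.0]heptan-4-yl]-6-methylhepta-1,5-dien-3-yl 3-methylbut-2-enoate F8, which is displaced with inversion by caesium angelate (20, Cs2CO3; 18-crown-6, toluene, rt) to give 21.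

3. Step 8. Facial selectivity at C8 may be poor, because the ring stereocentres are remote and the ligand alone must control the aldehyde face, and aldehyde 14 may isomerise into conjugation under the amine. The fallback sets out from 12 and returns at 15; it moves the stereo-defining bond from C7–C8 to C8–C9. Reductive carbonylation of 12 (Pd(PPh3)4, CO, Bu3SnH, THF, 50 °C) should give 2-[(1R,2R)-2-[(tert-butyldimethylsilyl)oxy]-4-methyl-3-oxocyclohex-4-en-1-yl]prop-2-enal F6. Allylboration with (−)-B-allyldiisopinocampheylborane (from (+)-α-pinene; Et2O, −78 °C; ethanolamine work-up) should give (5R,6R)-6-[(tert-butyldimethylsilyl)oxy]-5-[(3S)-3-hydroxyhexa-1,5-dien-2-yl]-2-methylcyclohex-2-en-1-one F7 under reagent control. Cross-metathesis with 2-methylbut-2-ene (second-generation Grubbs catalyst, CH2Cl2, 40 °C) converts the terminal vinyl group into the prenyl terminus of 15.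

**Further compounds**

F1 | step 2 | ethyl (2E)-4-oxohex-2-enoate | CCOC(=O)/C=C/C(=O)CC
F2 | step 2 | ethyl (1S,2S)-2-[(tert-butyldimethylsilyl)oxy]-4-methyl-5-oxocyclohex-3-ene-1-carboxylate | O=C1C[C@H](C(=O)OCC)[C@@H](O[Si](C)(C)C(C)(C)C)C=C1C
F3 | step 2 | ethyl (1S,2R,3S,6S)-2-[(tert-butyldimethylsilyl)oxy]-6-methyl-5-oxo-7-oxabicyclo[4.1.0]heptane-3-carboxylate | O=C1C[C@H](C(=O)OCC)[C@@H](O[Si](C)(C)C(C)(C)C)[C@@H]2O[C@]12C
F4 | step 2 | ethyl (1S,5R,6R)-6-[(tert-butyldimethylsilyl)oxy]-5-hydroxy-4-methylcyclohex-3-ene-1-carboxylate | O[C@@H]1C(C)=CC[C@H](C(=O)OCC)[C@H]1O[Si](C)(C)C(C)(C)C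
F5 | step 2 | (1S,5R,6R)-6-[(tert-butyldimethylsilyl)oxy]-5-hydroxy-4-methylcyclohex-3-ene-1-carbaldehyde | O[C@@H]1C(C)=CC[C@H](C=O)[C@H]1O[Si](C)(C)C(C)(C)C
F6 | step 8 | 2-[(1R,2R)-2-[(tert-butyldimethylsilyl)oxy]-4-methyl-3-oxocyclohex-4-en-1-yl]prop-2-enal | O=C1C(C)=CC[C@H](C(=C)C=O)[C@H]1O[Si](C)(C)C(C)(C)C
F7 | step 8 | (5R,6R)-6-[(tert-butyldimethylsilyl)oxy]-5-[(3S)-3-hydroxyhexa-1,5-dien-2-yl]-2-methylcyclohex-2-en-1-one | O=C1C(C)=CC[C@H](C(=C)[C@@H](O)CC=C)[C@H]1O[Si](C)(C)C(C)(C)C
F8 | step 12 | (3S)-2-[(1S,3R,4R,6S)-1-methyl-2-oxo-3-{[(trifluoromethyl)sulfonyl]oxy}-7-oxabicyclo[4.1.0]heptan-4-yl]-6-methylhepta-1,5-dien-3-yl 3-methylbut-2-enoate | C=C([C@H](CC=C(C)C)OC(=O)C=C(C)C)[C@H]1C[C@@H]2O[C@]2(C)C(=O)[C@@H]1OS(=O)(=O)C(F)(F)F
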